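**Strategy.** The ring C1–C6 is a cyclohex-5-ene-1,4-dione with a quaternary carbon: carbonyl carbons C2 and C5 with the C3=C4 alkene between them are a masked 2,5-dioxygenated furan, and quaternary C1 with methylene C6 is a 1,1-disubstituted alkene. The route rests on a catalyst-controlled Diels–Alder reaction of a 2,5-bis(silyloxy)furan with a 2-alkylacrolein. In one operation it forms C1–C2 and C5–C6, closes the carbocycle at the enedione oxidation level and sets C1. The dienophile carries the whole C1'–C15' chain with its anti-diol as silyl ethers; its formyl group is later homologated to the acetate arm.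

Key step: step 10

Remarks on the chemistry:
- Locants follow the target: ring C1–C6, chain C1'–C15'. The diol is anti (12'S,13'R) and ring C1 is R.
- Cycloadduct 16 is written as its exo-formyl isomer and enol ether 17 as an E/Z mixture. Endo/exo, both bridgehead configurations and the enol ether geometry disappear in step 12.
- tert-Butyldimethylsilyl is used on the diol (inert to i-Bu2AlH, ylide, the Lewis acid and dilute acid) and on the furan (its bulk slows silyl transfer).
- Assumed bought as reagents: allyl(diisopropylamino)dimethylsilane, (+)-B-methoxydiisopinocampheylborane, the (S)-oxazaborolidine of step 10 and (methoxymethyl)triphenylphosphonium chloride.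

**Step 1**
Reactants: 1 (2E,6E)-farnesol
Product: 2 (2E,6E)-farnesyl bromide
Conditions: PBr3 (0.4 equiv), Et2O, −10 → 0 °C
Reagents that add atoms: phosphorus tribromide BrP(Br)Br
Why: Bromination of a primary allylic alcohol through its phosphite ester (SN2 displacement by bromide) at low temperature should keep the 2E geometry and avoid allylic transposition.

**Step 2**
Reactants: 3 tert-butyl acetate; 2 (2E,6E)-farnesyl bromide
Product: 5 tert-butyl (4E,8E)-5,9,13-trimethyltetradeca-4,8,12-trienoate, via lithium enolate 4 (not isolated)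
Conditions: LiN(i-Pr)2, THF, −78 °C; then 2, DMPU, −78 → −20 °C
Reagents that add atoms: none
Why: Ester enolate alkylation: the tert-butyl acetate enolate does not self-condense at −78 °C and should displace the primary allylic bromide by SN2 at the unsubstituted terminus.

**Step 3**
Reactants: 5 tert-butyl (4E,8E)-5,9,13-trimethyltetradeca-4,8,12-trienoate
Product: 7 tert-butyl (4E,8E,12E)-5,9,13-trimethyl-14-oxotetradeca-4,8,12-trienoate, via allylic alcohol 6 (not isolated)
Conditions: SeO2 (cat.), t-BuOOH, salicylic acid (cat.), CH2Cl2, 0 °C → rt; crude mixture, then MnO2, CH2Cl2, rt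
Reagents that add atoms: tert-butyl hydroperoxide CC(C)(C)OO (terminal oxygen source, delivered through selenium dioxide O=[Se]=O)
Why: Riley allylic oxidation (ene reaction, then [2,3]-sigmatropic shift) is selective for the E-methyl of the terminal isopropylidene group, and MnO2 should converge the alcohol/aldehyde mixture on the E-enal.

**Step 4**
Reactants: 7 tert-butyl (4E,8E,12E)-5,9,13-trimethyl-14-oxotetradeca-4,8,12-trienoate
Product: 9 tert-butyl (4E,8E,12E,14S,15R)-14,15-dihydroxy-5,9,13-trimethylheptadeca-4,8,12,16-tetraenoate, via borinate 8 (not isolated)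
Conditions: allyl(diisopropylamino)dimethylsilane, n-BuLi, TMEDA, Et2O, 0 °C; (+)-Ipc2BOMe [from (−)-α-pinene], −78 °C; BF3·OEt2; then 7, −78 °C; then KF, KHCO3, 30% H2O2, THF/MeOH, rt
Reagents that add atoms: allyl(diisopropylamino)dimethylsilane C=CC[Si](C)(C)N(C(C)C)C(C)C; hydrogen peroxide OO
Why: Allylboration of the enal (1,2-addition) through a closed chair transition state: the E-γ-silylallyl borane gives the anti relationship, the isopinocampheyl groups from (−)-α-pinene direct attack to the Re face of the aldehyde (14S, hence 15R), and Tamao–Fleming oxidation replaces silicon by hydroxyl with retention.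

**Step 5**
Reactants: 9 tert-butyl (4E,8E,12E,14S,15R)-14,15-dihydroxy-5,9,13-trimethylheptadeca-4,8,12,16-tetraenoate
Product: 10 tert-butyl (4E,8E,12E,14S,15R)-14,15-dihydroxy-5,9,13,17-tetramethyloctadeca-4,8,12,16-tetraenoate
Conditions: 2-methylbut-2-ene (large excess), [RuCl2(=CHPh)(PCy3)(H2IMes)] (second-generation Grubbs catalyst, 5 mol%), CH2Cl2, 35–40 °C
Reagents that add atoms: 2-methylbut-2-ene CC=C(C)C
Why: Olefin cross-metathesis: the monosubstituted allylic alkene should exchange its methylene for isopropylidene, while the trisubstituted chain alkenes are too hindered to compete.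

**Step 6**
Reactants: 10 tert-butyl (4E,8E,12E,14S,15R)-14,15-dihydroxy-5,9,13,17-tetramethyloctadeca-4,8,12,16-tetraenoate
Product: 11 tert-butyl (4E,8E,12E,14S,15R)-14,15-bis(tert-butyldimethylsilyloxy)-5,9,13,17-tetramethyloctadeca-4,8,12,16-tetraenoate
Conditions: TBSOTf, 2,6-lutidine, CH2Cl2, −78 → 0 °C
Reagents that add atoms: tert-butyldimethylsilyl triflate CC(C)(C)[Si](C)(C)OS(=O)(=O)C(F)(F)F
Why: O-Silylation with the silyl triflate is reactive enough for the hindered second hydroxyl of the vicinal diol, and at low temperature the tert-butyl ester should stay intact.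

**Step 7**
Reactants: 11 tert-butyl (4E,8E,12E,14S,15R)-14,15-bis(tert-butyldimethylsilyloxy)-5,9,13,17-tetramethyloctadeca-4,8,12,16-tetraenoate
Product: 12 (4E,8E,12E,14S,15R)-14,15-bis(tert-butyldimethylsilyloxy)-5,9,13,17-tetramethyloctadeca-4,8,12,16-tetraenal
Conditions: i-Bu2AlH (1.1 equiv), CH2Cl2, −78 °C; MeOH, then aq. potassium sodium tartrate
Reagents that add atoms: none
Why: Partial hydride reduction of an ester: at −78 °C the tetrahedral aluminium hemiacetal should persist and release the aldehyde only on work-up.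

**Step 8**
Reactants: 12 (4E,8E,12E,14S,15R)-14,15-bis(tert-butyldimethylsilyloxy)-5,9,13,17-tetramethyloctadeca-4,8,12,16-tetraenal
Product: 13 (4E,8E,12E,14S,15R)-14,15-bis(tert-butyldimethylsilyloxy)-5,9,13,17-tetramethyl-2-methylideneoctadeca-4,8,12,16-tetraenal
Conditions: 37% aq. CH2O, pyrrolidine (10 mol%), propionic acid (10 mol%), i-PrOH, 45 °C
Reagents that add atoms: formaldehyde C=O
Why: Amine-catalysed Mannich-type α-methylenation (enamine addition to formaldehyde, then elimination) converts an α-unbranched aldehyde into the 2-alkylacrolein without affecting silyl ethers or the chain alkenes.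

**Step 9**
Reactants: 14 succinic anhydride
Product: 15 2,5-bis(tert-butyldimethylsilyloxy)furan
Conditions: TBSOTf (2.1 equiv), Et3N, Et2O, 0 °C → rt; distilled under reduced pressure
Reagents that add atoms: tert-butyldimethylsilyl triflate CC(C)(C)[Si](C)(C)OS(=O)(=O)C(F)(F)F
Why: Double soft enolisation and O-silylation of the cyclic anhydride gives the aromatic bis(silyl ketene acetal), a known route to 2,5-bis(silyloxy)furans.

**Step 10**
Reactants: 13 (4E,8E,12E,14S,15R)-14,15-bis(tert-butyldimethylsilyloxy)-5,9,13,17-tetramethyl-2-methylideneoctadeca-4,8,12,16-tetraenal; 15 2,5-bis(tert-butyldimethylsilyloxy)furan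
Product: 16 (1S,2R,4S)-1,4-bis(tert-butyldimethylsilyloxy)-2-[(2E,6E,10E,12S,13R)-12,13-bis(tert-butyldimethylsilyloxy)-3,7,11,15-tetramethylhexadeca-2,6,10,14-tetraen-1-yl]-7-oxabicyclo[2.2.1]hept-5-ene-2-carbaldehyde (formyl exo)
Conditions: (3aS)-1-(2-methylphenyl)-3,3-diphenyltetrahydro-1H,3H-pyrrolo[1,2-c][1,3,2]oxazaborole (20 mol%), Tf2NH (18 mol%), CH2Cl2, −78 °C; 13, then 15 (2 equiv) added slowly; Et3N quench at −78 °C, filtration through Et3N-deactivated silica
Reagents that add atoms: none
Why: Proposed new method: the N-protonated (S)-oxazaborolidine should bind the formyl oxygen of 13 (B–O coordination plus a formyl C–H···O contact), hold the s-trans enal over one C-phenyl group and leave only the Si face of the α-carbon open, so that furan 15 adds across C1=C6 in a LUMO-lowered, asynchronous [4+2] in which bonding to the unhindered methylene C6 leads and bonding to the future quaternary carbon follows. The closest known reaction types are the racemic [4+2] additions of 2,5-bis(silyloxy)furans to acrylic dienophiles and the oxazaborolidinium-catalysed Diels–Alder reactions of 2-alkyl- and 2-haloacroleins with simple dienes. The six-membered carbocycle closes by intermolecular [4+2] annulation, both C–C bonds forming on one face of the alkene (at the stepwise limit a Mukaiyama–Michael addition followed by six-membered closure of the boron enolate onto the silyloxy-stabilised cation), and it emerges as the oxygen-bridged bis-silyl ketal. The quaternary stereocentre (ring C1, C2 of the bicycle) is set by the catalyst's facial shielding; the two bridgehead ketal centres follow from the suprafacial addition and the exo/endo preference and are erased when the ketal is opened. The step needs enantioface selectivity and reaction at the alkene instead of the formyl carbon: the twofold-symmetric diene removes any regiochemical question, the 2-alkyl group fixes the enal geometry on boron, the other alkenes of 13 are unactivated and trisubstituted, and the bulky silyl groups slow silyl transfer and ketene-acetal-type aldol attack.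

**Step 11**
Reactants: 16 the cycloadduct carbaldehyde
Product: 17 (1S,2R,4S)-1,4-bis(tert-butyldimethylsilyloxy)-2-[(2E,6E,10E,12S,13R)-12,13-bis(tert-butyldimethylsilyloxy)-3,7,11,15-tetramethylhexadeca-2,6,10,14-tetraen-1-yl]-2-(2-methoxyethenyl)-7-oxabicyclo[2.2.1]hept-5-ene (E/Z mixture)
Conditions: Ph3P(CH2OMe)Cl, KN(SiMe3)2, THF, 0 °C; then 16, −78 → 0 °C
Reagents that add atoms: (methoxymethyl)triphenylphosphonium chloride COC[P+](c1ccccc1)(c1ccccc1)c1ccccc1.[Cl-]
Why: Wittig olefination with the small unstabilised methoxymethylene ylide: the aldehyde has no α-hydrogen and cannot be enolised, and silyl ethers and the bis-silyl ketal are stable to the base.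

**Step 12**
Reactants: 17 the methyl enol ether
Product: 18 2-[(1S)-1-[(2E,6E,10E,12S,13R)-12,13-bis(tert-butyldimethylsilyloxy)-3,7,11,15-tetramethylhexadeca-2,6,10,14-tetraen-1-yl]-2,5-dioxocyclohex-3-en-1-yl]acetaldehyde (same spatial arrangement at C1 as in the target; the descriptor changes only through the priority rules)
Conditions: 0.5 M aq. HCl/THF (1:4), 0 °C → rt, stopped when the enol ether is consumed; used directly
Reagents that add atoms: water O
Why: Acid hydrolysis: protonation of the enol ether and loss of methanol gives the homologous aldehyde, and the bridging bis-silyl ketal collapses to the C2 and C5 ketones leaving C3=C4, while the hindered secondary silyl ethers should survive brief dilute acid.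

**Step 13**
Reactants: 18 the aldehyde
Product: 19 2-[(1R)-1-[(2E,6E,10E,12S,13R)-12,13-bis(tert-butyldimethylsilyloxy)-3,7,11,15-tetramethylhexadeca-2,6,10,14-tetraen-1-yl]-2,5-dioxocyclohex-3-en-1-yl]acetic acid
Conditions: NaClO2, NaH2PO4, 2-methylbut-2-ene, t-BuOH/H2O, 0 °C → rt
Reagents that add atoms: sodium chlorite [Na+].[O-]Cl=O
Why: Pinnick oxidation is selective for aldehydes, and 2-methylbut-2-ene traps hypochlorous acid so that the chain alkenes and the enedione should be untouched.

**Step 14**
Reactants: 19 the carboxylic acid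
Product: 20 methyl 2-[(1R)-1-[(2E,6E,10E,12S,13R)-12,13-bis(tert-butyldimethylsilyloxy)-3,7,11,15-tetramethylhexadeca-2,6,10,14-tetraen-1-yl]-2,5-dioxocyclohex-3-en-1-yl]acetate
Conditions: MeI, KHCO3, DMF, rt
Reagents that add atoms: iodomethane CI
Why: Carboxylate O-alkylation (SN2 on iodomethane): bicarbonate is too weak a base to enolise the enedione, and the method avoids diazoalkanes, which add to enediones.

**Step 15**
Reactants: 20 the bis-silyl methyl ester
Product: 21 methyl 2-[(1R)-1-[(2E,6E,10E,12S,13R)-12,13-dihydroxy-3,7,11,15-tetramethylhexadeca-2,6,10,14-tetraen-1-yl]-2,5-dioxocyclohex-3-en-1-yl]acetate (target)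
Conditions: HF·pyridine, pyridine, THF, 0 °C → rt
Reagents that add atoms: none
Why: Fluoride-mediated cleavage of the two silyl ethers under buffered, weakly acidic conditions should leave the methyl ester, the enedione and the bis-allylic diol intact.

**Compound list**

1 | (2E,6E)-farnesol | CC(C)=CCC/C(C)=C/CC/C(C)=C/CO | starting material
2 | (2E,6E)-farnesyl bromide | CC(C)=CCC/C(C)=C/CC/C(C)=C/CBr | intermediate
3 | tert-butyl acetate | CC(=O)OC(C)(C)C | starting material
4 | lithium enolate of tert-butyl acetate | [Li+].[O-]C(=C)OC(C)(C)C | intermediate (not isolated)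
5 | tert-butyl (4E,8E)-5,9,13-trimethyltetradeca-4,8,12-trienoate | CC(C)(C)OC(=O)CC/C=C(\C)CC/C=C(\C)CCC=C(C)C | intermediate
6 | tert-butyl (4E,8E,12E)-14-hydroxy-5,9,13-trimethyltetradeca-4,8,12-trienoate | CC(C)(C)OC(=O)CC/C=C(\C)CC/C=C(\C)CC/C=C(\C)CO | intermediate (not isolated)
7 | tert-butyl (4E,8E,12E)-5,9,13-trimethyl-14-oxotetradeca-4,8,12-trienoate | CC(C)(C)OC(=O)CC/C=C(\C)CC/C=C(\C)CC/C=C(\C)C=O | intermediate
8 | (14S,15R) O-diisopinocampheylboryl adduct bearing the (diisopropylamino)dimethylsilyl group on C15 | CC(C)(C)OC(=O)CC/C=C(\C)CC/C=C(\C)CC/C=C(\C)[C@H](OB([C@H]1C[C@H]2C[C@@H]([C@@H]1C)C2(C)C)[C@H]1C[C@H]2C[C@@H]([C@@H]1C)C2(C)C)[C@H]([Si](C)(C)N(C(C)C)C(C)C)C=C | intermediate (not isolated)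
9 | tert-butyl (4E,8E,12E,14S,15R)-14,15-dihydroxy-5,9,13-trimethylheptadeca-4,8,12,16-tetraenoate | CC(C)(C)OC(=O)CC/C=C(\C)CC/C=C(\C)CC/C=C(\C)[C@H](O)[C@H](O)C=C | intermediate
10 | tert-butyl (4E,8E,12E,14S,15R)-14,15-dihydroxy-5,9,13,17-tetramethyloctadeca-4,8,12,16-tetraenoate | CC(C)(C)OC(=O)CC/C=C(\C)CC/C=C(\C)CC/C=C(\C)[C@H](O)[C@H](O)C=C(C)C | intermediate
11 | tert-butyl (4E,8E,12E,14S,15R)-14,15-bis(tert-butyldimethylsilyloxy)-5,9,13,17-tetramethyloctadeca-4,8,12,16-tetraenoate | CC(C)(C)OC(=O)CC/C=C(\C)CC/C=C(\C)CC/C=C(\C)[C@H](O[Si](C)(C)C(C)(C)C)[C@H](O[Si](C)(C)C(C)(C)C)C=C(C)C | intermediate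
12 | (4E,8E,12E,14S,15R)-14,15-bis(tert-butyldimethylsilyloxy)-5,9,13,17-tetramethyloctadeca-4,8,12,16-tetraenal | O=CCC/C=C(\C)CC/C=C(\C)CC/C=C(\C)[C@H](O[Si](C)(C)C(C)(C)C)[C@H](O[Si](C)(C)C(C)(C)C)C=C(C)C | intermediate
13 | (4E,8E,12E,14S,15R)-14,15-bis(tert-butyldimethylsilyloxy)-5,9,13,17-tetramethyl-2-methylideneoctadeca-4,8,12,16-tetraenal | O=CC(=C)C/C=C(\C)CC/C=C(\C)CC/C=C(\C)[C@H](O[Si](C)(C)C(C)(C)C)[C@H](O[Si](C)(C)C(C)(C)C)C=C(C)C | intermediate (key-step precursor)
14 | succinic anhydride | O=C1CCC(=O)O1 | starting material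
15 | 2,5-bis(tert-butyldimethylsilyloxy)furan | CC(C)(C)[Si](C)(C)Oc1ccc(O[Si](C)(C)C(C)(C)C)o1 | intermediate (key-step precursor)
16 | (1S,2R,4S)-1,4-bis(silyloxy)-7-oxabicyclo[2.2.1]hept-5-ene-2-carbaldehyde with the chain on C2, formyl exo | O=C[C@@]1(C/C=C(\C)CC/C=C(\C)CC/C=C(\C)[C@H](O[Si](C)(C)C(C)(C)C)[C@H](O[Si](C)(C)C(C)(C)C)C=C(C)C)C[C@]2(O[Si](C)(C)C(C)(C)C)C=C[C@@]1(O[Si](C)(C)C(C)(C)C)O2 | intermediate (key-step product)
17 | 2-(2-methoxyethenyl) analogue of 16, E/Z mixture | COC=C[C@@]1(C/C=C(\C)CC/C=C(\C)CC/C=C(\C)[C@H](O[Si](C)(C)C(C)(C)C)[C@H](O[Si](C)(C)C(C)(C)C)C=C(C)C)C[C@]2(O[Si](C)(C)C(C)(C)C)C=C[C@@]1(O[Si](C)(C)C(C)(C)C)O2 | intermediate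
18 | (1S)-2,5-dioxocyclohex-3-en-1-yl acetaldehyde with the bis-silylated chain on C1 | O=CC[C@@]1(C/C=C(\C)CC/C=C(\C)CC/C=C(\C)[C@H](O[Si](C)(C)C(C)(C)C)[C@H](O[Si](C)(C)C(C)(C)C)C=C(C)C)CC(=O)C=CC1=O | intermediate
19 | (1R)-2,5-dioxocyclohex-3-en-1-yl acetic acid with the bis-silylated chain on C1 | OC(=O)C[C@@]1(C/C=C(\C)CC/C=C(\C)CC/C=C(\C)[C@H](O[Si](C)(C)C(C)(C)C)[C@H](O[Si](C)(C)C(C)(C)C)C=C(C)C)CC(=O)C=CC1=O | intermediate
20 | methyl ester of 19 | COC(=O)C[C@@]1(C/C=C(\C)CC/C=C(\C)CC/C=C(\C)[C@H](O[Si](C)(C)C(C)(C)C)[C@H](O[Si](C)(C)C(C)(C)C)C=C(C)C)CC(=O)C=CC1=O | intermediate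
21 | methyl 2-[(1R)-1-[(2E,6E,10E,12S,13R)-12,13-dihydroxy-3,7,11,15-tetramethylhexadeca-2,6,10,14-tetraen-1-yl]-2,5-dioxocyclohex-3-en-1-yl]acetate | COC(=O)C[C@@]1(C/C=C(\C)CC/C=C(\C)CC/C=C(\C)[C@H](O)[C@H](O)C=C(C)C)CC(=O)C=CC1=O | target

**Totals.** 15 steps in all; longest linear sequence 14 steps (steps 1–8 and 10–15); the diene is made in one step (step 9).

**Steps most likely to fail**

1. Step 10 (Proposed new method). Three processes may defeat it:
   - silyl transfer from the furan releases an achiral silyl triflimide that catalyses the background reaction and erodes facial selectivity;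
   - the furan reacts as a ketene acetal through its β-carbon in aldol or Michael mode instead of as a 2,5-diene;
   - the labile adduct undergoes cycloreversion or ketal opening during work-up.

   Fallback (known chemistry, giving up catalyst control): 13 and 15 are combined without the chiral catalyst (toluene, 60–80 °C, or catalytic Me2AlCl at −78 °C), the known racemic manifold of bis(silyloxy)furans. This should give 16 together with the diastereomeric exo cycloadduct F1, in comparable amounts since the remote chain stereocentres cannot bias the ring. The mixture is carried through the operations of steps 11–14, via the diastereomeric enol ether F2, the epimeric aldehyde F3 and the epimeric acid F4, to 20 and its C1-epimeric methyl ester F5. These two diastereomers are separated by preparative HPLC on a chiral stationary phase. The fallback sets out from 13 and 15 and returns to the route at 20.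

2. Step 12. The acid strength needed to hydrolyse the enol ether may also strip the silyl ethers from the bis-allylic diol, and the γ-keto aldehyde may degrade by aldol-type self-reaction before it is oxidised. Fallback (sets out from 16, returns at 20, replaces steps 11–14): Horner–Wittig homologation to the ester oxidation level. Lithiated (dimethoxymethyl)diphenylphosphine oxide (LiN(i-Pr)2, THF, −100 °C) adds to the formyl group of 16 to give the β-hydroxy phosphine oxide F6. KOt-Bu in THF eliminates diphenylphosphinate to give the ketene dimethyl acetal F7. Very mild aqueous acid (AcOH/THF/H2O, rt) then hydrolyses the ketene acetal directly to the methyl ester and opens the bis-silyl ketal, giving 20 without a free aldehyde, chlorite oxidation or esterification.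

3. Step 3. The allylic oxidation may stall at low conversion, over-oxidise, or leak to the internal allylic positions. Fallback (sets out from 5, returns at 7): degrade and rebuild the terminus. Terminal-selective bromohydrin formation (NBS, THF/H2O, 0 °C) gives the bromohydrin F8, and K2CO3 in MeOH closes it to the terminal epoxide F9. H5IO6 in THF/Et2O cleaves the epoxide to the trisnor aldehyde F10. An E-selective Wittig reaction with the stabilised ylide Ph3P=C(CH3)CHO (toluene, 90 °C) then gives enal 7.

**Further compounds**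

F1 | step 10 | (1R,2S,4R)-cycloadduct, diastereomer of 16 (formyl exo) | O=C[C@]1(C/C=C(\C)CC/C=C(\C)CC/C=C(\C)[C@H](O[Si](C)(C)C(C)(C)C)[C@H](O[Si](C)(C)C(C)(C)C)C=C(C)C)C[C@@]2(O[Si](C)(C)C(C)(C)C)C=C[C@]1(O[Si](C)(C)C(C)(C)C)O2
F2 | step 10 | methyl enol ether from F1 (E/Z mixture) | COC=C[C@]1(C/C=C(\C)CC/C=C(\C)CC/C=C(\C)[C@H](O[Si](C)(C)C(C)(C)C)[C@H](O[Si](C)(C)C(C)(C)C)C=C(C)C)C[C@@]2(O[Si](C)(C)C(C)(C)C)C=C[C@]1(O[Si](C)(C)C(C)(C)C)O2
F3 | step 10 | C1 epimer of aldehyde 18 | O=CC[C@]1(C/C=C(\C)CC/C=C(\C)CC/C=C(\C)[C@H](O[Si](C)(C)C(C)(C)C)[C@H](O[Si](C)(C)C(C)(C)C)C=C(C)C)CC(=O)C=CC1=O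
F4 | step 10 | C1 epimer of acid 19 | OC(=O)C[C@]1(C/C=C(\C)CC/C=C(\C)CC/C=C(\C)[C@H](O[Si](C)(C)C(C)(C)C)[C@H](O[Si](C)(C)C(C)(C)C)C=C(C)C)CC(=O)C=CC1=O
F5 | step 10 | C1 epimer of methyl ester 20 | COC(=O)C[C@]1(C/C=C(\C)CC/C=C(\C)CC/C=C(\C)[C@H](O[Si](C)(C)C(C)(C)C)[C@H](O[Si](C)(C)C(C)(C)C)C=C(C)C)CC(=O)C=CC1=O
F6 | step 12 | β-hydroxy phosphine oxide adduct of 16 (carbinol epimers) | COC(OC)(P(=O)(c1ccccc1)c1ccccc1)C(O)[C@@]1(C/C=C(\C)CC/C=C(\C)CC/C=C(\C)[C@H](O[Si](C)(C)C(C)(C)C)[C@H](O[Si](C)(C)C(C)(C)C)C=C(C)C)C[C@]2(O[Si](C)(C)C(C)(C)C)C=C[C@@]1(O[Si](C)(C)C(C)(C)C)O2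
F7 | step 12 | ketene dimethyl acetal (2,2-dimethoxyethenyl analogue of 16) | COC(OC)=C[C@@]1(C/C=C(\C)CC/C=C(\C)CC/C=C(\C)[C@H](O[Si](C)(C)C(C)(C)C)[C@H](O[Si](C)(C)C(C)(C)C)C=C(C)C)C[C@]2(O[Si](C)(C)C(C)(C)C)C=C[C@@]1(O[Si](C)(C)C(C)(C)C)O2
F8 | step 3 | tert-butyl (4E,8E)-12-bromo-13-hydroxy-5,9,13-trimethyltetradeca-4,8-dienoate (racemic at C12) | CC(C)(C)OC(=O)CC/C=C(\C)CC/C=C(\C)CCC(Br)C(C)(C)O
F9 | step 3 | tert-butyl (4E,8E)-11-(3,3-dimethyloxiran-2-yl)-5,9-dimethylundeca-4,8-dienoate (racemic epoxide) | CC(C)(C)OC(=O)CC/C=C(\C)CC/C=C(\C)CCC1OC1(C)C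
F10 | step 3 | tert-butyl (4E,8E)-5,9-dimethyl-12-oxododeca-4,8-dienoate | CC(C)(C)OC(=O)CC/C=C(\C)CC/C=C(\C)CCC=O
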